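Retrosynthesis: the two C3''–CH3 bonds of the carbinol are cut first (methyl nucleophiles on a lactone carbonyl), then C6–C1'' (alkyne hydroarylation), then the C5–O acyl bond, and last ring C (C2 from DMF, C4–C4a by Friedel–Crafts acylation).
Enabling feature: the C5 hydroxyl and the C6 chain C1''–C2''–C3''(OH)Me2 together are a masked six-membered lactone, C5–O–C3''(=O)–C2''–C1''–C6, fused to ring A; a three-atom acyl tether on the C5 oxygen can reach only C6, because the other ortho carbon, C4a, is quaternary.
Forward: ring A (phloroglucinol) is C-acylated and ring C is closed with one carbon; after a change of protecting groups only the chelated C5–OH is free, and it is esterified with propiolic acid.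
Gold then closes the 2-pyranone ring D from the ester onto C6 (C6–C1''); the lactone alkene is hydrogenated, two methyl groups open the lactone to the C5 phenol and the dimethylcarbinol, and hydrogenolysis frees the phenols.
Stereochemistry: the target has no stereocentre and no stereogenic double bond, so nothing has to be controlled.

Key step: step 5

Remark on the chemistry: ring B is brought in as its dimethyl ether, because a free 2-hydroxyphenylacetic acid lactonises under BF3 and a free 2'-hydroxyl offers a competing benzofuran closure in the one-carbon step. The side chain is numbered C1'' (on C6) to C3'' (carbinol carbon).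

Step 1
Reactants: 1 phloroglucinol; 2 2,4-dimethoxyphenylacetic acid
Product: 4 5,7-dihydroxy-2',4'-dimethoxyisoflavone, via deoxybenzoin 3 (not isolated)
Conditions: BF3·OEt2 (neat), 85 °C; then DMF, MeSO2Cl, 70 °C; aqueous NaOAc
Reagents that add atoms: N,N-dimethylformamide, CN(C)C=O
Why: Friedel–Crafts C-acylation of the symmetric triphenol in BF3·OEt2 (a Houben–Hoesch-type deoxybenzoin synthesis) can give only one ketone, and the iminium salt made from DMF and MeSO2Cl then formylates the activated methylene so that a flanking ring A hydroxyl closes ring C with loss of dimethylamine, which is the standard one-pot deoxybenzoin route to 5,7-dihydroxyisoflavones.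

Step 2
Reactants: 4 5,7-dihydroxy-2',4'-dimethoxyisoflavone
Product: 5 2'-hydroxygenistein (5,7,2',4'-tetrahydroxyisoflavone)
Conditions: BBr3 (7 equiv), CH2Cl2, −78 °C to rt; MeOH, H2O
Reagents that add atoms: none
Why: Lewis-acid ether cleavage (BBr3 O-demethylation) removes both aryl methyl groups by bromide attack on the boron-complexed ethers and leaves the isoflavone nucleus untouched.

Step 3
Reactants: 5 2'-hydroxygenistein
Product: 6 7,2',4'-tri-O-benzyl-2'-hydroxygenistein (5-OH free)
Conditions: BnBr (3.1 equiv), K2CO3, acetone, reflux
Reagents that add atoms: benzyl bromide, BrCc1ccccc1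
Why: Williamson etherification takes the three acidic, unchelated phenols at C7, C2' and C4', while the C5 hydroxyl, held in a hydrogen bond to the C4 carbonyl, should stay free when the halide is limited to three equivalents.

Step 4
Reactants: 6 7,2',4'-tri-O-benzyl-2'-hydroxygenistein; 7 propiolic acid
Product: 9 7,2',4'-tri-O-benzyl-2'-hydroxygenistein 5-propiolate, via O-acylisourea 8 (not isolated)
Conditions: DCC (2 equiv), DMAP (5 mol %), CH2Cl2, −20 °C to rt
Reagents that add atoms: none
Why: Steglich-type carbodiimide esterification, in which the O-acylisourea of the alkynoic acid is an acyl donor electrophilic enough to acylate even the hydrogen-bonded C5 phenol (as routine acylations of 5-hydroxyisoflavones show), while low temperature and little DMAP hold back amine addition to the ynoate.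

Step 5
Reactants: 9 7,2',4'-tri-O-benzyl-2'-hydroxygenistein 5-propiolate
Product: 10 5-(benzyloxy)-9-[2,4-bis(benzyloxy)phenyl]-2H,10H-pyrano[2,3-f]chromene-2,10-dione (isoflavone with 2-pyranone ring D fused across C5–O and C6)
Conditions: [(t-Bu)2(2-biphenylyl)P]Au(NCMe)SbF6 (5 mol %, monovalent gold), ClCH2CH2Cl, 50 °C
Reagents that add atoms: none
Why: The cationic monovalent gold complex binds the terminal alkyne of the ynoate as a π-acid, C6 of ring A attacks the alkyne terminus anti to gold in a Friedel–Crafts sense, and rearomatisation followed by protodeauration releases the lactone alkene and the catalyst. The closest known reaction is the gold-catalysed intramolecular hydroarylation of aryl propiolates to coumarins, applied here to the 5-ester of a chromone. The one new ring, the 2-pyranone ring D fused across C5–O and C6, closes in the 6-endo-dig mode, with both alkyne carbons ending inside the ring. No stereocentre is formed. The step needs site selectivity for C6 over C8 and over the more electron-rich ring B, and the O–C(=O)–C tether on the C5 oxygen secures it, since it reaches only an ortho carbon and the other one, C4a, is quaternary; C6 is also the electronically favoured carbon (ortho to the C7 ether, para to O1, meta to the C4 carbonyl).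

Step 6
Reactants: 10 pyranone-fused isoflavone
Product: 11 5-(benzyloxy)-9-[2,4-bis(benzyloxy)phenyl]-3,4-dihydro-2H,10H-pyrano[2,3-f]chromene-2,10-dione (dihydrocoumarin-type lactone)
Conditions: H2 (5 atm), RhCl(PPh3)3 (10 mol %), toluene–THF, 50 °C
Reagents that add atoms: none
Why: Homogeneous hydrogenation with RhCl(PPh3)3 saturates the cis-disubstituted lactone alkene, as it does in coumarin itself, while the trisubstituted, oxygen-bearing C2=C3 alkene of ring C binds rhodium poorly and aryl benzyl ethers are inert to this catalyst.

Step 7
Reactants: 11 dihydrocoumarin-type lactone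
Product: 13 7,2',4'-tris(benzyloxy)-5-hydroxy-6-(3-hydroxy-3-methylbutyl)isoflavone, via methyl ketone 12 (not isolated)
Conditions: MeMgBr (3 equiv), CeCl3 (3 equiv, dried), THF, −78 to −40 °C; aqueous NH4Cl
Reagents that add atoms: methylmagnesium bromide, C[Mg]Br
Why: Double addition of an organocerium (Grignard-derived) methyl nucleophile to the aryl lactone, in which the first addition expels the C5 phenoxide and leaves a methyl ketone and the second gives the tertiary alkoxide; the carbonyl-selective, weakly basic cerium reagent should prefer the activated aryl ester and the ketone over the hindered vinylogous-ester C4 carbonyl, which is deactivated further once the peri phenoxide is free.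

Step 8
Reactants: 13 7,2',4'-tris(benzyloxy)-5-hydroxy-6-(3-hydroxy-3-methylbutyl)isoflavone
Product: 14 luteone hydrate (5,7,2',4'-tetrahydroxy-6-(3-hydroxy-3-methylbutyl)isoflavone)
Conditions: H2 (1 atm), 10% Pd/C, EtOAc–MeOH, rt
Reagents that add atoms: none
Why: Catalytic hydrogenolysis of the three aryl benzyl ethers under neutral conditions frees the phenols without acid, which would close the carbinol onto the C5 or C7 hydroxyl as a chroman, and the reaction is stopped after three equivalents of hydrogen so that C2=C3 is kept.

Compound list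
1 | phloroglucinol | Oc1cc(O)cc(O)c1 | starting material
2 | 2,4-dimethoxyphenylacetic acid | COc1ccc(CC(=O)O)c(OC)c1 | starting material
3 | 2-(2,4-dimethoxyphenyl)-1-(2,4,6-trihydroxyphenyl)ethanone (deoxybenzoin, not isolated) | COc1ccc(CC(=O)c2c(O)cc(O)cc2O)c(OC)c1 | intermediate
4 | 5,7-dihydroxy-2',4'-dimethoxyisoflavone | COc1ccc(-c2coc3cc(O)cc(O)c3c2=O)c(OC)c1 | intermediate
5 | 2'-hydroxygenistein (5,7,2',4'-tetrahydroxyisoflavone) | O=c1c(-c2ccc(O)cc2O)coc2cc(O)cc(O)c12 | intermediate
6 | 7,2',4'-tri-O-benzyl-2'-hydroxygenistein | O=c1c(-c2ccc(OCc3ccccc3)cc2OCc2ccccc2)coc2cc(OCc3ccccc3)cc(O)c12 | intermediate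
7 | propiolic acid | C#CC(=O)O | starting material
8 | O-propioloyl-N,N'-dicyclohexylisourea (not isolated) | C#CC(=O)OC(=NC1CCCCC1)NC1CCCCC1 | intermediate
9 | 7,2',4'-tri-O-benzyl-2'-hydroxygenistein 5-propiolate | C#CC(=O)Oc1cc(OCc2ccccc2)cc2occ(-c3ccc(OCc4ccccc4)cc3OCc3ccccc3)c(=O)c12 | intermediate
10 | 5-(benzyloxy)-9-[2,4-bis(benzyloxy)phenyl]-2H,10H-pyrano[2,3-f]chromene-2,10-dione | O=c1ccc2c(OCc3ccccc3)cc3occ(-c4ccc(OCc5ccccc5)cc4OCc4ccccc4)c(=O)c3c2o1 | intermediate
11 | 5-(benzyloxy)-9-[2,4-bis(benzyloxy)phenyl]-3,4-dihydro-2H,10H-pyrano[2,3-f]chromene-2,10-dione | O=C1CCc2c(OCc3ccccc3)cc3occ(-c4ccc(OCc5ccccc5)cc4OCc4ccccc4)c(=O)c3c2O1 | intermediate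
12 | 7,2',4'-tris(benzyloxy)-5-hydroxy-6-(3-oxobutyl)isoflavone (methyl ketone, not isolated) | CC(=O)CCc1c(OCc2ccccc2)cc2occ(-c3ccc(OCc4ccccc4)cc3OCc3ccccc3)c(=O)c2c1O | intermediate
13 | 7,2',4'-tris(benzyloxy)-5-hydroxy-6-(3-hydroxy-3-methylbutyl)isoflavone | CC(C)(O)CCc1c(OCc2ccccc2)cc2occ(-c3ccc(OCc4ccccc4)cc3OCc3ccccc3)c(=O)c2c1O | intermediate
14 | luteone hydrate | CC(C)(O)CCc1c(O)cc2occ(-c3ccc(O)cc3O)c(=O)c2c1O | target

Total step count: 8. Longest linear sequence: 8 steps (from 1 and 2 to 14).

Steps most likely to fail

Step 5. Ring A carries the chromone carbonyl and may attack the gold-bound alkyne too slowly, so that hydration of the alkyne or cleavage of the activated aryl ester could outrun ring closure. The fallback gives up the tether and reaches C6 through the free phenol, setting out from 6. Iodination with BnMe3N·ICl2 and CaCO3 in CH2Cl2–MeOH, conditions that halogenate phenols ortho to the hydroxyl and leave aryl ethers such as ring B alone, should give 7,2',4'-tris(benzyloxy)-5-hydroxy-6-iodoisoflavone F1. A Heck reaction with 2-methylbut-3-en-2-ol (Pd(OAc)2, Bu4NCl, NaHCO3, DMF, 80 °C) should then give 7,2',4'-tris(benzyloxy)-5-hydroxy-6-[(E)-3-hydroxy-3-methylbut-1-enyl]isoflavone F2. Hydrogenation over Pd/C in EtOAc, which saturates the alkene and removes the benzyl groups in one operation, comes back to the route at the target 14.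

Step 6. Hydrogen uptake at the conjugated lactone alkene, flanked by the C7 benzyloxy group, may be too slow at a pressure and temperature that still spare C2=C3. The fallback sets out from 10 and carries the alkene through the methyl addition. MeMgBr with CeCl3 in THF at −78 °C should add twice at the lactone carbonyl in the 1,2 sense and open the ring to 7,2',4'-tris(benzyloxy)-5-hydroxy-6-[(Z)-3-hydroxy-3-methylbut-1-enyl]isoflavone F3. This compound is kept away from acid, which would close it to a 2,2-dimethylchromene, and is hydrogenated at once over Pd/C in EtOAc with a trace of NaHCO3; alkene and benzyl groups go together and the route is rejoined at 14.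

Step 4. Acyl transfer to the hydrogen-bonded phenol may be slower than rearrangement of the O-acylisourea to an N-acylurea and amine-initiated oligomerisation of the ynoate. The fallback sets out from 6, masks the alkyne terminus and uses a preformed acyl chloride on the phenoxide. 3-(Trimethylsilyl)propiolic acid with (COCl)2 and catalytic DMF gives 3-(trimethylsilyl)propioloyl chloride F4. The sodium phenoxide of 6 (NaH, THF, 0 °C) is acylated with it to 7,2',4'-tri-O-benzyl-2'-hydroxygenistein 5-[3-(trimethylsilyl)propiolate] F5. Buffered fluoride (Bu4NF, AcOH, THF, −20 °C) removes the silyl group and returns to the route at 9.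

Further compounds
F1 | step 5 | 7,2',4'-tris(benzyloxy)-5-hydroxy-6-iodoisoflavone | O=c1c(-c2ccc(OCc3ccccc3)cc2OCc2ccccc2)coc2cc(OCc3ccccc3)c(I)c(O)c12
F2 | step 5 | 7,2',4'-tris(benzyloxy)-5-hydroxy-6-[(E)-3-hydroxy-3-methylbut-1-enyl]isoflavone | CC(C)(O)/C=C/c1c(OCc2ccccc2)cc2occ(-c3ccc(OCc4ccccc4)cc3OCc3ccccc3)c(=O)c2c1O
F3 | step 6 | 7,2',4'-tris(benzyloxy)-5-hydroxy-6-[(Z)-3-hydroxy-3-methylbut-1-enyl]isoflavone | CC(C)(O)/C=C\c1c(OCc2ccccc2)cc2occ(-c3ccc(OCc4ccccc4)cc3OCc3ccccc3)c(=O)c2c1O
F4 | step 4 | 3-(trimethylsilyl)propioloyl chloride | C[Si](C)(C)C#CC(Cl)=O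
F5 | step 4 | 7,2',4'-tri-O-benzyl-2'-hydroxygenistein 5-[3-(trimethylsilyl)propiolate] | C[Si](C)(C)C#CC(=O)Oc1cc(OCc2ccccc2)cc2occ(-c3ccc(OCc4ccccc4)cc3OCc3ccccc3)c(=O)c12
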